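**Plan**
- The target is the hexadecanoate of a benzylic alcohol on a diaryl ether. Ring A carries CH2O, OMe and OH; ring B is a methyl 6-hydroxy-4-methylbenzoate. There is no stereocentre and no stereogenic double bond, so no stereocontrol is needed.
- First cut: C3–C4 of the hexadecanoyl chain. C3 lies β to the ester carbonyl C1, so C1–C3 can be carried as an acrylate on the benzylic oxygen of ring A. Its CH2 terminus (C3) accepts the tridecyl radical (C4–C16) released by decarboxylation of an N-acyloxyphthalimide of tetradecanoic acid (Giese addition).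
- Second cut: the acrylate C(=O)–O bond. The benzylic CH2OH comes from an ortho-formyl group that first activates the ether coupling.
- Third cut: the diaryl ether C–O bond at ring A C2 (Ullmann coupling). Ring B enters as symmetric methyl 2,6-dihydroxy-4-methylbenzoate, so mono-arylation leaves the free, ester-chelated OH of the target.
- Ring A comes from 3-hydroxy-5-methoxybenzaldehyde by ortho-bromination and MOM protection. Both rings are bought as arenes.
- Forward order: bromide, diaryl ether, benzylic alcohol, acrylate, chain joined by radical conjugate addition, MOM removed.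

Key step: step 7

Remark: ring A is numbered as in aldehyde 1 (formyl on C1, bromine or ether oxygen on C2, hydroxyl on C3, methoxy on C5); compounds 1, 4 and 8 are taken as purchasable.

Step 1
Reactants: 1 3-hydroxy-5-methoxybenzaldehyde
Product: 2 2-bromo-3-hydroxy-5-methoxybenzaldehyde
Conditions: NBS (1.0 equiv), i-Pr2NH (10 mol %), CH2Cl2, 0 °C
Reagents that add atoms: N-bromosuccinimide, O=C1CCC(=O)N1Br
Why: Amine-mediated ortho-bromination of a phenol (electrophilic aromatic substitution, the N-bromoamine being delivered through an O–H···N hydrogen bond); of the two ortho positions, C2 is also para to the methoxy group and should react first, as in the C2-bromination of 3,5-dimethoxybenzaldehyde.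

Step 2
Reactants: 2 2-bromo-3-hydroxy-5-methoxybenzaldehyde
Product: 3 2-bromo-5-methoxy-3-(methoxymethoxy)benzaldehyde
Conditions: MOMCl (1.5 equiv), i-Pr2NEt (2 equiv), CH2Cl2, 0 °C to rt
Reagents that add atoms: chloromethyl methyl ether, COCCl
Why: Williamson-type O-alkylation to the MOM ether masks the phenol that would otherwise compete as a nucleophile in the copper coupling; the acetal should survive base, hydride and radical conditions.

Step 3
Reactants: 3 2-bromo-5-methoxy-3-(methoxymethoxy)benzaldehyde; 4 methyl 2,6-dihydroxy-4-methylbenzoate (3 equiv)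
Product: 5 methyl 2-[2-formyl-4-methoxy-6-(methoxymethoxy)phenoxy]-6-hydroxy-4-methylbenzoate
Conditions: CuI (10 mol %), picolinic acid (20 mol %), K3PO4 (2 equiv), degassed DMSO, 90 °C
Reagents that add atoms: none
Why: Ullmann-type copper-catalysed diaryl ether synthesis, favoured by the ortho-formyl group of the bromide; the two hydroxyls of 4 are equivalent, so an excess of 4 should give the mono-ether with the second, ester-chelated OH left free.

Step 4
Reactants: 5 methyl 2-[2-formyl-4-methoxy-6-(methoxymethoxy)phenoxy]-6-hydroxy-4-methylbenzoate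
Product: 6 methyl 2-hydroxy-6-[2-(hydroxymethyl)-4-methoxy-6-(methoxymethoxy)phenoxy]-4-methylbenzoate
Conditions: NaBH4 (1 equiv), MeOH/THF, 0 °C; aq. NH4Cl
Reagents that add atoms: none
Why: Chemoselective borohydride reduction of the aryl aldehyde; the methyl ester, the MOM acetal and the diaryl ether are inert at 0 °C, and methanol as solvent holds the methyl ester against lactonisation by the new alkoxide.

Step 5
Reactants: 6 methyl 2-hydroxy-6-[2-(hydroxymethyl)-4-methoxy-6-(methoxymethoxy)phenoxy]-4-methylbenzoate
Product: 7 methyl 2-hydroxy-6-[4-methoxy-2-(methoxymethoxy)-6-[(prop-2-enoyloxy)methyl]phenoxy]-4-methylbenzoate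
Conditions: acryloyl chloride (1.1 equiv), 2,4,6-collidine (1.5 equiv), BHT (trace), CH2Cl2, −40 to 0 °C
Reagents that add atoms: acryloyl chloride, C=CC(Cl)=O
Why: Acyl chloride esterification with a weak pyridine base and no DMAP; the primary benzylic alcohol should be acylated far faster than the ring-B phenol, which is hydrogen-bonded to its ester carbonyl and is not deprotonated by collidine.

Step 6
Reactants: 8 tetradecanoic acid
Product: 9 1,3-dioxoisoindolin-2-yl tetradecanoate
Conditions: N-hydroxyphthalimide (1.0 equiv), DIC (1.1 equiv), DMAP (5 mol %), CH2Cl2, rt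
Reagents that add atoms: N-hydroxyphthalimide, O=C1c2ccccc2C(=O)N1O
Why: Carbodiimide (Steglich-type) esterification gives the redox-active N-acyloxyphthalimide, the activating group that allows single-electron reduction and decarboxylation of the fatty acid.

Step 7
Reactants: 7 methyl 2-hydroxy-6-[4-methoxy-2-(methoxymethoxy)-6-[(prop-2-enoyloxy)methyl]phenoxy]-4-methylbenzoate; 9 1,3-dioxoisoindolin-2-yl tetradecanoate (1.5 equiv)
Product: 10 methyl 2-[2-[(hexadecanoyloxy)methyl]-4-methoxy-6-(methoxymethoxy)phenoxy]-6-hydroxy-4-methylbenzoate
Conditions: Ru(bpy)3(PF6)2 (1 mol %), Hantzsch ester (2 equiv), i-Pr2NEt·HBF4 (1 equiv), degassed CH2Cl2, blue LEDs, rt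
Reagents that add atoms: none
Why: Reductive photoredox decarboxylative Giese addition: Ru(I), generated from photoexcited Ru(II) and Hantzsch ester, transfers one electron to the N-acyloxyphthalimide 9, which loses phthalimide anion and CO2 to give the primary tridecyl radical; this nucleophilic radical adds to the unsubstituted CH2 terminus of the acrylate of 7 (the future C3), and the α-ester radical so formed is capped by hydrogen-atom transfer from Hantzsch ester. The closest known reaction type is the conjugate addition of alkyl radicals from redox-active esters of aliphatic acids, primary ones included, to acrylate esters. No ring is closed and no stereocentre is formed. The step needs regioselectivity for the β-carbon, secured by the polarity match of alkyl radical and acrylate and by the unhindered terminus, and it needs single addition, secured because the electrophilic adduct radical is reduced faster than it adds to a second electron-poor alkene. Cyclisation of the adduct radical onto ring A is not expected because the Z-ester geometry holds it away from the arene, and the aryl ethers, the MOM acetal and the chelated phenol lie outside the redox window of the ruthenium couple.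

Step 8
Reactants: 10 methyl 2-[2-[(hexadecanoyloxy)methyl]-4-methoxy-6-(methoxymethoxy)phenoxy]-6-hydroxy-4-methylbenzoate
Product: 11 Betaethrin E, methyl 2-hydroxy-6-[2-[(hexadecanoyloxy)methyl]-6-hydroxy-4-methoxyphenoxy]-4-methylbenzoate
Conditions: ZnBr2 (1.5 equiv), n-PrSH (3 equiv), CH2Cl2, 0 °C, 10–15 min
Reagents that add atoms: none
Why: Lewis acid/thiol cleavage of an aryl MOM ether: ZnBr2 activates the acetal and the thiol traps the methoxymethyl cation, so that the benzylic hexadecanoate and the methyl ester should stay intact and the electron-rich ring A should not be alkylated.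

**Compound list**
1 | 3-hydroxy-5-methoxybenzaldehyde | O=Cc1cc(O)cc(OC)c1 | starting material
2 | 2-bromo-3-hydroxy-5-methoxybenzaldehyde | O=Cc1cc(OC)cc(O)c1Br | intermediate
3 | 2-bromo-5-methoxy-3-(methoxymethoxy)benzaldehyde | O=Cc1cc(OC)cc(OCOC)c1Br | intermediate
4 | methyl 2,6-dihydroxy-4-methylbenzoate | COC(=O)c1c(O)cc(C)cc1O | starting material
5 | methyl 2-[2-formyl-4-methoxy-6-(methoxymethoxy)phenoxy]-6-hydroxy-4-methylbenzoate | O=Cc1cc(OC)cc(OCOC)c1Oc1cc(C)cc(O)c1C(=O)OC | intermediate
6 | methyl 2-hydroxy-6-[2-(hydroxymethyl)-4-methoxy-6-(methoxymethoxy)phenoxy]-4-methylbenzoate | OCc1cc(OC)cc(OCOC)c1Oc1cc(C)cc(O)c1C(=O)OC | intermediate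
7 | methyl 2-hydroxy-6-[4-methoxy-2-(methoxymethoxy)-6-[(prop-2-enoyloxy)methyl]phenoxy]-4-methylbenzoate | C=CC(=O)OCc1cc(OC)cc(OCOC)c1Oc1cc(C)cc(O)c1C(=O)OC | intermediate
8 | tetradecanoic acid | CCCCCCCCCCCCCC(=O)O | starting material
9 | 1,3-dioxoisoindolin-2-yl tetradecanoate | CCCCCCCCCCCCCC(=O)ON1C(=O)c2ccccc2C1=O | intermediate
10 | methyl 2-[2-[(hexadecanoyloxy)methyl]-4-methoxy-6-(methoxymethoxy)phenoxy]-6-hydroxy-4-methylbenzoate | CCCCCCCCCCCCCCCC(=O)OCc1cc(OC)cc(OCOC)c1Oc1cc(C)cc(O)c1C(=O)OC | intermediate
11 | Betaethrin E | CCCCCCCCCCCCCCCC(=O)OCc1cc(OC)cc(O)c1Oc1cc(C)cc(O)c1C(=O)OC | target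

Total step count: 8. Longest linear sequence: 7 steps (1 → 2 → 3 → 5 → 6 → 7 → 10 → 11; steps 1–5, 7 and 8).

**Steps most likely to fail**

Step 3. The C–O bond formation may stall at the doubly ortho-substituted bromide with a chelated, weakly nucleophilic phenoxide, so that protodebromination of 3 and double arylation of 4 take over. The fallback uses ligand coupling at iodine(III) instead of copper catalysis. It sets out from 3, which is converted by copper-catalysed halogen exchange (aromatic Finkelstein reaction; CuI, NaI, trans-N,N'-dimethylcyclohexane-1,2-diamine, dioxane, 110 °C) into 2-iodo-5-methoxy-3-(methoxymethoxy)benzaldehyde F1. Brief oxidation with mCPBA/TsOH·H2O (MeCN, rt) gives [2-formyl-4-methoxy-6-(methoxymethoxy)phenyl](hydroxy)(tosyloxy)-λ3-iodane F2, which is treated in the same flask with 1,3,5-trimethoxybenzene to give [2-formyl-4-methoxy-6-(methoxymethoxy)phenyl](2,4,6-trimethoxyphenyl)iodonium 4-methylbenzenesulfonate F3. This salt should arylate 4 without metal (K2CO3, MeCN, 40 °C), the ortho-formyl aryl group being transferred in preference to the trimethoxyphenyl group. The fallback comes back to the route at 5.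

Step 1. The bromination may lose regiocontrol (attack para to the hydroxyl at C6 or between the two oxygens at C4) or run on to dibromination. The fallback uses directed ortho-metalation instead of electrophilic substitution. It sets out from 1, which is protected (MOMCl, i-Pr2NEt, CH2Cl2) as 3-methoxy-5-(methoxymethoxy)benzaldehyde F4. Addition of lithium N,N,N'-trimethylethylenediamide (THF, −20 °C) masks the aldehyde as lithium {[2-(dimethylamino)ethyl](methyl)amino}[3-methoxy-5-(methoxymethoxy)phenyl]methanolate F5. n-BuLi should remove the proton at C2, between the amino alkoxide and the OMOM group, to give lithium {[2-(dimethylamino)ethyl](methyl)amino}[2-lithio-5-methoxy-3-(methoxymethoxy)phenyl]methanolate F6. 1,2-Dibromotetrafluoroethane (−78 °C) then gives lithium {[2-(dimethylamino)ethyl](methyl)amino}[2-bromo-5-methoxy-3-(methoxymethoxy)phenyl]methanolate F7, and aqueous work-up releases the aldehyde. The fallback comes back to the route at 3.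

Step 5. The acylation may lose chemoselectivity (acylation of the ring-B phenol), or the alcohol may be diverted by intramolecular transesterification onto the ring-B ester to an eight-membered lactone. The fallback activates the alcohol instead of the acid. It sets out from 6, which is esterified with acrylic acid under Mitsunobu conditions (PPh3, DIAD, THF, 0 °C). Only the benzylic alcohol is activated, and the carboxylate, more acidic than either phenol, is the nucleophile. The fallback comes back at 7 and makes no new compound.

Further compounds
F1 | step 3 | 2-iodo-5-methoxy-3-(methoxymethoxy)benzaldehyde | O=Cc1cc(OC)cc(OCOC)c1I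
F2 | step 3 | [2-formyl-4-methoxy-6-(methoxymethoxy)phenyl](hydroxy)(tosyloxy)-λ3-iodane | O=Cc1cc(OC)cc(OCOC)c1I(O)OS(=O)(=O)c1ccc(C)cc1
F3 | step 3 | [2-formyl-4-methoxy-6-(methoxymethoxy)phenyl](2,4,6-trimethoxyphenyl)iodonium 4-methylbenzenesulfonate | O=Cc1cc(OC)cc(OCOC)c1[I+]c1c(OC)cc(OC)cc1OC.Cc1ccc(cc1)S(=O)(=O)[O-]
F4 | step 1 | 3-methoxy-5-(methoxymethoxy)benzaldehyde | O=Cc1cc(OC)cc(OCOC)c1
F5 | step 1 | lithium {[2-(dimethylamino)ethyl](methyl)amino}[3-methoxy-5-(methoxymethoxy)phenyl]methanolate | [Li]OC(N(C)CCN(C)C)c1cc(OC)cc(OCOC)c1
F6 | step 1 | lithium {[2-(dimethylamino)ethyl](methyl)amino}[2-lithio-5-methoxy-3-(methoxymethoxy)phenyl]methanolate | [Li]OC(N(C)CCN(C)C)c1cc(OC)cc(OCOC)c1[Li]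
F7 | step 1 | lithium {[2-(dimethylamino)ethyl](methyl)amino}[2-bromo-5-methoxy-3-(methoxymethoxy)phenyl]methanolate | [Li]OC(N(C)CCN(C)C)c1cc(OC)cc(OCOC)c1Br
F0 | step 5 | none | none
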